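**Plan**
- Retrosynthesis cuts, in this order: the two lactone bonds at O1 (O1–C8a and O1–C2), the C8–acyl bond, the C4–C4a bond, and the C2=C3 bond of a cinnamate.
- Forward: the C2–C3–C4 chain is made on ring B as a cinnamate, ring A is joined at C4 as a 1,3-dimethoxyarene, the acyl group enters at the future C8, and the lactone, the only ring formed, closes last.
- Enabling feature: O1 on C8a lies ortho to the C8 ketone and within lactonising distance of the C2 carboxyl. Ring A therefore needs only O5 and O7 until the end, and C4a and C8 are the two mutually activated positions of a resorcinol ether.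
- Stereochemistry: the single centre C4 (S) comes from a rhodium/(S)-BINAP 1,4-addition and is not touched afterwards.
- Protection: acetate on the ring B oxygen, methyl on O5 and O7, benzyl on the carboxyl.

Key step: step 5

Numbering: chroman-2-one numbering of the target is used throughout (O1, C2, C3, C4, C4a, C5 to C8, C8a); ring A is the benzo ring, ring B the 4-hydroxyphenyl group.

Assumption: the facial sense in step 2 is taken from the accepted model for BINAP–rhodium aryl complexes, in which the (S) ligand binds an enoate through the Si face at C2; should the sense prove opposite, the (R) ligand would be used.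

**Step 1**
Reactants: 1 4-formylphenyl acetate; 2 benzyl (triphenylphosphoranylidene)acetate
Product: 3 benzyl (E)-3-(4-acetoxyphenyl)prop-2-enoate
Conditions: CH2Cl2, rt
Reagents that add atoms: none
Why: Wittig olefination with a stabilised ylide should give the (E)-enoate under neutral conditions that leave the aryl acetate untouched.

**Step 2**
Reactants: 3 benzyl (E)-3-(4-acetoxyphenyl)prop-2-enoate; 4 2,4-dimethoxyphenylboronic acid
Product: 5 benzyl (3S)-3-(4-acetoxyphenyl)-3-(2,4-dimethoxyphenyl)propanoate
Conditions: [Rh(OH)((S)-BINAP)]2 (1.5 mol %), 4 (2.5 equiv), dioxane/H2O 10:1, 50 °C (BINAP = 2,2'-bis(diphenylphosphino)-1,1'-binaphthyl)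
Reagents that add atoms: none
Why: In this Hayashi–Miyaura asymmetric 1,4-addition the aryl–rhodium complex of (S)-BINAP should bind the (E)-enoate through its C2 Si face, which for this cinnamate is also the C3 Si face, so that syn carbometalation places the dimethoxyphenyl group on that face and sets the (S) centre, while the base-free hydroxorhodium conditions keep the acetate.

**Step 3**
Reactants: 5 benzyl (3S)-3-(4-acetoxyphenyl)-3-(2,4-dimethoxyphenyl)propanoate; 6 3-phenylpropanoic acid
Product: 7 benzyl (3S)-3-(4-acetoxyphenyl)-3-[2,4-dimethoxy-5-(3-phenylpropanoyl)phenyl]propanoate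
Conditions: 6 (1.3 equiv), (CF3CO)2O (3 equiv), 85 % H3PO4 (0.3 equiv), CH2Cl2, 0 °C to rt
Reagents that add atoms: none
Why: Friedel–Crafts acylation by the mixed trifluoroacetic anhydride should occur only at the ring A carbon para to one methoxy and ortho to the other (the future C8), because the site between the two methoxy groups is shielded, the other aryl rings are far less nucleophilic, and no metal Lewis acid is present to attack the benzyl ester or the ethers.

**Step 4**
Reactants: 7 benzyl (3S)-3-(4-acetoxyphenyl)-3-[2,4-dimethoxy-5-(3-phenylpropanoyl)phenyl]propanoate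
Product: 8 (3S)-3-(4-acetoxyphenyl)-3-[2,4-dimethoxy-5-(3-phenylpropanoyl)phenyl]propanoic acid
Conditions: H2 (1 atm), 10 % Pd/C, EtOAc, rt
Reagents that add atoms: none
Why: Hydrogenolysis of the benzyl ester should free the acid under neutral conditions that spare the aryl acetate, the methyl ethers and the electron-rich aryl ketone.

**Step 5**
Reactants: 8 (3S)-3-(4-acetoxyphenyl)-3-[2,4-dimethoxy-5-(3-phenylpropanoyl)phenyl]propanoic acid
Product: 10 (4S)-4-(4-acetoxyphenyl)-5,7-dimethoxy-8-(3-phenylpropanoyl)chroman-2-one, via aryl trifluoroacetate 9 (not isolated)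
Conditions: Pd(OAc)2 (10 mol %), PhI(OCOCF3)2 (1.5 equiv), CF3CO2H/ClCH2CH2Cl 1:1, 50 °C
Reagents that add atoms: bis(trifluoroacetoxy)iodobenzene, O=C(OI(OC(=O)C(F)(F)F)c1ccccc1)C(F)(F)F
Why: Proposed new method: the C8 ketone binds electrophilic divalent palladium and steers it to C8a–H, the only ortho C–H of the ketone, giving a five-membered palladacycle; PhI(OCOCF3)2 oxidises this to tetravalent palladium, C–O reductive elimination gives the aryl trifluoroacetate 9, and the neighbouring carboxyl group takes over the phenolic oxygen by acyl exchange through its mixed trifluoroacetic anhydride, releasing CF3CO2H. The closest known reaction type is the ketone-directed palladium-catalysed ortho C–H hydroxylation of aryl ketones with a trivalent-iodine oxidant in trifluoroacetic acid, which has not been shown for a C–H flanked by two substituents or coupled to lactonisation in the same flask. The lactone ring closes by a 6-exo-trig acyl substitution of O1 at C2. No stereocentre is formed, and C4, which carries no acidic hydrogen, should not be disturbed. The step needs site selectivity for C8a over C6–H, the ring B C–H bonds and the CH2 next to the ketone: chelation reaches only C8a because C7 carries methoxy, the protonated acid is a poor directing group in CF3CO2H, the acetate keeps ring B electron-poor toward both palladium and the oxidant, and the C5 methoxy leaves O1 as the only phenolic oxygen the acid can acylate. Capture of the new oxygen as an ester should also guard the now trioxygenated ring A against over-oxidation.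

**Step 6**
Reactants: 10 (4S)-4-(4-acetoxyphenyl)-5,7-dimethoxy-8-(3-phenylpropanoyl)chroman-2-one
Product: 12 (4S)-4-(4-hydroxyphenyl)-5,7-dimethoxy-8-(3-phenylpropanoyl)chroman-2-one, via ring-opened methyl ester 11 (not isolated)
Conditions: TsOH·H2O (0.2 equiv), MeOH, 60 °C; then solvent exchange to PhMe, 90 °C with removal of MeOH
Reagents that add atoms: none
Why: Acid-catalysed transesterification should remove the acetate and open the lactone to the methyl ester 11, and since O5 is still methylated the acid-catalysed relactonisation in hot toluene can close only onto O1.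

**Step 7**
Reactants: 12 (4S)-4-(4-hydroxyphenyl)-5,7-dimethoxy-8-(3-phenylpropanoyl)chroman-2-one
Product: 13 (4S)-5,7-dihydroxy-4-(4-hydroxyphenyl)-8-(3-phenylpropanoyl)chroman-2-one
Conditions: BBr3 (6 equiv), CH2Cl2, −78 to 0 °C; cold H2O quench
Reagents that add atoms: none
Why: BBr3 should cleave both aryl methyl ethers (the C7 ether helped by chelation to the C8 ketone) without opening the aryl lactone, and because O1 and O5 are meta to each other across C4a the acyl group cannot pass to O5 unless the ring is first opened.

**Compound list**
1 | 4-formylphenyl acetate | CC(=O)Oc1ccc(C=O)cc1 | starting material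
2 | benzyl (triphenylphosphoranylidene)acetate | O=C(C=P(c1ccccc1)(c1ccccc1)c1ccccc1)OCc1ccccc1 | starting material
3 | benzyl (E)-3-(4-acetoxyphenyl)prop-2-enoate | CC(=O)Oc1ccc(/C=C/C(=O)OCc2ccccc2)cc1 | intermediate
4 | 2,4-dimethoxyphenylboronic acid | COc1ccc(B(O)O)c(OC)c1 | starting material
5 | benzyl (3S)-3-(4-acetoxyphenyl)-3-(2,4-dimethoxyphenyl)propanoate | O=C(OCc1ccccc1)C[C@@H](c1ccc(OC(C)=O)cc1)c1ccc(OC)cc1OC | intermediate
6 | 3-phenylpropanoic acid | OC(=O)CCc1ccccc1 | starting material
7 | benzyl (3S)-3-(4-acetoxyphenyl)-3-[2,4-dimethoxy-5-(3-phenylpropanoyl)phenyl]propanoate | O=C(OCc1ccccc1)C[C@@H](c1ccc(OC(C)=O)cc1)c1cc(C(=O)CCc2ccccc2)c(OC)cc1OC | intermediate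
8 | (3S)-3-(4-acetoxyphenyl)-3-[2,4-dimethoxy-5-(3-phenylpropanoyl)phenyl]propanoic acid | OC(=O)C[C@@H](c1ccc(OC(C)=O)cc1)c1cc(C(=O)CCc2ccccc2)c(OC)cc1OC | intermediate
9 | (3S)-3-(4-acetoxyphenyl)-3-[4,6-dimethoxy-3-(3-phenylpropanoyl)-2-(trifluoroacetoxy)phenyl]propanoic acid | OC(=O)C[C@@H](c1ccc(OC(C)=O)cc1)c1c(OC(=O)C(F)(F)F)c(C(=O)CCc2ccccc2)c(OC)cc1OC | intermediate
10 | (4S)-4-(4-acetoxyphenyl)-5,7-dimethoxy-8-(3-phenylpropanoyl)chroman-2-one | O=C1C[C@@H](c2ccc(OC(C)=O)cc2)c2c(OC)cc(OC)c(C(=O)CCc3ccccc3)c2O1 | intermediate
11 | methyl (3S)-3-[2-hydroxy-4,6-dimethoxy-3-(3-phenylpropanoyl)phenyl]-3-(4-hydroxyphenyl)propanoate | COC(=O)C[C@@H](c1ccc(O)cc1)c1c(O)c(C(=O)CCc2ccccc2)c(OC)cc1OC | intermediate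
12 | (4S)-4-(4-hydroxyphenyl)-5,7-dimethoxy-8-(3-phenylpropanoyl)chroman-2-one | O=C1C[C@@H](c2ccc(O)cc2)c2c(OC)cc(OC)c(C(=O)CCc3ccccc3)c2O1 | intermediate
13 | (4S)-5,7-dihydroxy-4-(4-hydroxyphenyl)-8-(3-phenylpropanoyl)chroman-2-one | O=C1C[C@@H](c2ccc(O)cc2)c2c(O)cc(O)c(C(=O)CCc3ccccc3)c2O1 | target

**Totals**
Total step count: 7. Longest linear sequence: 7 steps (1 to 13).

**Steps most likely to fail**

Step 5. Palladation of the C8a–H bond, flanked by the acyl group and the C4 substituent, may be slower than undirected oxidation of ring A by the trivalent-iodine reagent (including attack at the benzylic C4–H) or than oxidation next to the ketone. Material would then be lost before the C–O bond forms. The fallback drops palladium and the directing group and uses the known iodine-mediated oxidative lactonisation of 3,3-diarylpropanoic acids that carry a para-alkoxy group. It sets out from acid 8, treated with PhI(OCOCF3)2 and BF3·OEt2 in CF3CO2H/CH2Cl2 at 0 °C, and returns to the route at lactone 10. In this mode ring A itself is oxidised and the carboxyl oxygen bonds at C4a (para to the C7 methoxy) or directly at C8a. A 1,2-shift of the acyloxy group can go only to C8a, since C5 is blocked by methoxy, and loss of the proton restores the arene. O1 then stems from the carboxyl group and only the C8a–O1 bond is made. No compound outside the list is formed (entry F0).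

Step 2. Protodeboronation of the electron-rich, ortho-substituted boronic acid may outrun insertion into the beta-aryl enoate, and a sluggish insertion may erode facial control. The fallback reverses the roles of the two aryl groups. It sets out from ylide 2, which with commercial 2,4-dimethoxybenzaldehyde (CH2Cl2, rt) should give benzyl (E)-3-(2,4-dimethoxyphenyl)prop-2-enoate F1. Commercial 4-acetoxyphenylboronic acid, a robust boron partner, is then added with [Rh(OH)((R)-BINAP)]2 in dioxane/H2O at 50 °C. With the aryl groups exchanged, the (R) ligand delivers the aryl group to the C3 Re face, which gives the same (S) centre, and the sequence returns to the route at 5.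

Step 3. Ring A may be trifluoroacetylated in place of acylated, the benzyl ester may be lost in the acidic medium, or the activated acid may cyclise onto its own phenyl ring before it reaches ring A. The fallback brings the acyl group in with the aryl nucleophile. It sets out from acid 6, which acylates commercial 1-bromo-2,4-dimethoxybenzene ((CF3CO)2O, H3PO4, where forcing is harmless) para to the C2 methoxy to give 1-(5-bromo-2,4-dimethoxyphenyl)-3-phenylpropan-1-one F2. Miyaura borylation (bis(pinacolato)diboron, PdCl2(dppf), KOAc, dioxane, 90 °C) should give 1-[2,4-dimethoxy-5-(4,4,5,5-tetramethyl-1,3,2-dioxaborolan-2-yl)phenyl]-3-phenylpropan-1-one F3. F3 is then added to enoate 3 under the catalyst of step 2, [Rh(OH)((S)-BINAP)]2 in dioxane/H2O, and the sequence returns to the route at 7.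

**Further compounds**
F0 | step 5 | none | none
F1 | step 2 | benzyl (E)-3-(2,4-dimethoxyphenyl)prop-2-enoate | COc1ccc(/C=C/C(=O)OCc2ccccc2)c(OC)c1
F2 | step 3 | 1-(5-bromo-2,4-dimethoxyphenyl)-3-phenylpropan-1-one | COc1cc(OC)c(C(=O)CCc2ccccc2)cc1Br
F3 | step 3 | 1-[2,4-dimethoxy-5-(4,4,5,5-tetramethyl-1,3,2-dioxaborolan-2-yl)phenyl]-3-phenylpropan-1-one | COc1cc(OC)c(C(=O)CCc2ccccc2)cc1B1OC(C)(C)C(C)(C)O1
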